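Everything rests on disconnecting C12a=C7a, the C2–C3 bond of the N12–H indole (ring B). Both atoms are carbonyl-derived: C12a is an anilide carbon already bonded to C12b of the bromoindole, and C7a is an ortho aryl ketone carbon carrying the C7–C6 chain as an acetal. One low-valent titanium oxo-amide coupling joins these two electrophilic carbons, closes ring B and delivers the 2,2'-biindole with all nineteen carbons of the target in place. The precursor is an N-(2-acylphenyl)indole-2-carboxamide in which C13 bears a nitrile; this blocks C13, so that ring C later closes at N5, and is reduced to the formyl group at the end.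

Key step: step 6

Remark on the chemistry: the formyl carbon is carried as a C13 nitrile from the outset, because a 2,2'-biindole with a free C13–H would be expected to trap the unmasked aldehyde at that carbon (closing to an indolo[2,3-a]carbazole) and not at N5; ethyl 6-bromo-1H-indole-2-carboxylate is taken as the commercial source of the bromoindole.

Step 1
Reactants: 1 2'-nitroacetophenone; 2 methyl formate
Product: 4 3,3-dimethoxy-1-(2-nitrophenyl)propan-1-one, via sodium enolate 3 (not isolated)
Conditions: NaOMe, THF, 0 °C to rt; then HCl in MeOH, 0 °C to rt; NaHCO3 quench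
Reagents that add atoms: methanol, CO
Why: A crossed Claisen condensation of the methyl ketone with non-enolisable methyl formate gives the chelated sodium enolate of the β-keto aldehyde, and acid-catalysed acetalisation in methanol then protects the far more electrophilic aldehyde carbon while the hindered, conjugated aryl ketone stays free.

Step 2
Reactants: 4 3,3-dimethoxy-1-(2-nitrophenyl)propan-1-one
Product: 5 1-(2-aminophenyl)-3,3-dimethoxypropan-1-one
Conditions: H2 (1 atm), 5% Pd/C, EtOAc, Et3N (trace), rt; filtered and used at once in step 5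
Reagents that add atoms: none
Why: Catalytic hydrogenation reduces the aromatic nitro group much faster than the aryl ketone, the neutral medium leaves the acetal untouched, and immediate use keeps the aniline from closing onto the acetal carbon to a 4-quinolone.

Step 3
Reactants: 6 ethyl 6-bromo-1H-indole-2-carboxylate
Product: 8 ethyl 6-bromo-3-cyano-1H-indole-2-carboxylate, via chlorosulfonyl amide 7 (not isolated)
Conditions: ClSO2NCO, MeCN, 0 °C to rt; then DMF, 0 °C to rt; ice water
Reagents that add atoms: chlorosulfonyl isocyanate, O=C=NS(=O)(=O)Cl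
Why: Electrophilic aromatic substitution by chlorosulfonyl isocyanate at C3, the only free nucleophilic carbon of the indole-2-carboxylate, gives the N-chlorosulfonyl carboxamide, which DMF dehydrates to the nitrile (the isocyanate cyanation of indoles).

Step 4
Reactants: 8 ethyl 6-bromo-3-cyano-1H-indole-2-carboxylate
Product: 9 6-bromo-3-cyano-1H-indole-2-carboxylic acid
Conditions: LiOH, THF–H2O, rt to 40 °C; then dilute aq. HCl
Reagents that add atoms: lithium hydroxide, [Li+].[OH-]
Why: Ester saponification with LiOH runs under conditions at which the conjugated nitrile and the aryl bromide are inert.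

Step 5
Reactants: 9 6-bromo-3-cyano-1H-indole-2-carboxylic acid; 5 1-(2-aminophenyl)-3,3-dimethoxypropan-1-one
Product: 11 6-bromo-3-cyano-N-[2-(3,3-dimethoxypropanoyl)phenyl]-1H-indole-2-carboxamide, via acid chloride 10 (not isolated)
Conditions: (COCl)2, DMF (cat.), CH2Cl2, 0 °C to rt, evaporate; then 5, pyridine, THF, 0 °C to rt
Reagents that add atoms: none
Why: Oxalyl chloride with catalytic DMF (Vilsmeier-type activation) converts the acid into its chloride, which acylates the weakly nucleophilic ortho-acyl aniline in an acyl chloride aminolysis, pyridine taking up HCl so that the acetal never meets acid.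

Step 6
Reactants: 11 6-bromo-3-cyano-N-[2-(3,3-dimethoxypropanoyl)phenyl]-1H-indole-2-carboxamide
Product: 12 6-bromo-2-[3-(2,2-dimethoxyethyl)-1H-indol-2-yl]-1H-indole-3-carbonitrile
Conditions: TiCl3, Zn dust, pyridine, DME, reflux (slurry pre-reduced before 11 is added); filtration through silica
Reagents that add atoms: none
Why: Low-valent titanium generated from TiCl3 and zinc reduces the aryl ketone to a titanium-bound ketyl at C7a, which adds to the adjacent anilide carbonyl C12a; the titanium diolate formed is then deoxygenated to the C12a=C7a double bond, and the pyrrole ring B is aromatic at once. The closest known reaction type is the McMurry-type reductive oxo-amide cyclisation of ortho-acylanilides to 2,3-disubstituted indoles, applied here to a new substrate. Ring B closes by a five-membered (5-exo-trig) attack of the C7a ketyl on the amide C=O, which the ortho arrangement makes much faster than intermolecular pinacol coupling. No stereocentre is created. The step needs chemoselectivity for the ketone–amide pair over the nitrile, the aryl bromide and the acetal: only that pair can form a five-membered titanium chelate, nitriles and aryl bromides are reduced far more slowly than ketones by this reagent, and pre-reduction of the TiCl3 with pyridine as buffer keeps the β-keto acetal away from strong Lewis acid. Should the acetal ionise after the indole has formed, N5 would trap C6 on the way to ring C, so that leak is harmless.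

Step 7
Reactants: 12 6-bromo-2-[3-(2,2-dimethoxyethyl)-1H-indol-2-yl]-1H-indole-3-carbonitrile
Product: 15 3-bromo-12H-pyrido[1,2-a:3,4-b']diindole-13-carbonitrile, via aldehyde 13 (not isolated), via cyclic hemiaminal 14 (not isolated)
Conditions: TsOH·H2O, 1,4-dioxane–H2O, 80 °C
Reagents that add atoms: none
Why: Aqueous acid hydrolyses the acetal, N5–H adds to the aldehyde carbon C6 in a 6-exo-trig closure and loss of water from the hemiaminal makes ring C aromatic (acetal hydrolysis followed by intramolecular N-cyclodehydration), while the C13 nitrile excludes the competing Friedel–Crafts closure at carbon so that N5 is the only nucleophile within reach.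

Step 8
Reactants: 15 3-bromo-12H-pyrido[1,2-a:3,4-b']diindole-13-carbonitrile
Product: 17 3-bromo-12H-pyrido[1,2-a:3,4-b']diindole-13-carbaldehyde, via aluminated aldimine 16 (not isolated)
Conditions: i-Bu2AlH (excess), THF–toluene, −78 to 0 °C; then dilute aq. HCl, rt
Reagents that add atoms: water, O
Why: In this partial reduction of a nitrile with i-Bu2AlH, N12–H is first deprotonated, one hydride then adds to the nitrile to give an N-aluminio aldimine that resists further reduction at low temperature, and aqueous acid hydrolyses it to the aldehyde without touching the aryl bromide or the heteroaromatic core.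

Compound list
1 | 2'-nitroacetophenone (1-(2-nitrophenyl)ethan-1-one) | CC(=O)c1ccccc1[N+](=O)[O-] | starting material
2 | methyl formate | COC=O | starting material
3 | sodium (Z)-3-(2-nitrophenyl)-3-oxoprop-1-en-1-olate | [Na+].[O-]/C=C\C(=O)c1ccccc1[N+](=O)[O-] | intermediate
4 | 3,3-dimethoxy-1-(2-nitrophenyl)propan-1-one | COC(OC)CC(=O)c1ccccc1[N+](=O)[O-] | intermediate
5 | 1-(2-aminophenyl)-3,3-dimethoxypropan-1-one | COC(OC)CC(=O)c1ccccc1N | intermediate
6 | ethyl 6-bromo-1H-indole-2-carboxylate | CCOC(=O)c1cc2ccc(Br)cc2[nH]1 | starting material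
7 | ethyl 6-bromo-3-[(chlorosulfonyl)carbamoyl]-1H-indole-2-carboxylate | CCOC(=O)c1[nH]c2cc(Br)ccc2c1C(=O)NS(=O)(=O)Cl | intermediate
8 | ethyl 6-bromo-3-cyano-1H-indole-2-carboxylate | CCOC(=O)c1[nH]c2cc(Br)ccc2c1C#N | intermediate
9 | 6-bromo-3-cyano-1H-indole-2-carboxylic acid | OC(=O)c1[nH]c2cc(Br)ccc2c1C#N | intermediate
10 | 6-bromo-3-cyano-1H-indole-2-carbonyl chloride | ClC(=O)c1[nH]c2cc(Br)ccc2c1C#N | intermediate
11 | 6-bromo-3-cyano-N-[2-(3,3-dimethoxypropanoyl)phenyl]-1H-indole-2-carboxamide | COC(OC)CC(=O)c1ccccc1NC(=O)c1[nH]c2cc(Br)ccc2c1C#N | intermediate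
12 | 6-bromo-2-[3-(2,2-dimethoxyethyl)-1H-indol-2-yl]-1H-indole-3-carbonitrile | COC(OC)Cc1c(-c2[nH]c3cc(Br)ccc3c2C#N)[nH]c2ccccc12 | intermediate
13 | 6-bromo-2-[3-(2-oxoethyl)-1H-indol-2-yl]-1H-indole-3-carbonitrile | O=CCc1c(-c2[nH]c3cc(Br)ccc3c2C#N)[nH]c2ccccc12 | intermediate
14 | 3-bromo-6-hydroxy-6,7-dihydro-12H-pyrido[1,2-a:3,4-b']diindole-13-carbonitrile (racemic at C6) | N#Cc1c2ccc(Br)cc2n2C(O)Cc3c4ccccc4[nH]c3-c12 | intermediate
15 | 3-bromo-12H-pyrido[1,2-a:3,4-b']diindole-13-carbonitrile | N#Cc1c2ccc(Br)cc2n2ccc3c4ccccc4[nH]c3c12 | intermediate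
16 | N,N12-bis(diisobutylaluminio) derivative of (3-bromo-12H-pyrido[1,2-a:3,4-b']diindol-13-yl)methanimine | CC(C)C[Al](CC(C)C)N=Cc1c2ccc(Br)cc2n2ccc3c4ccccc4n([Al](CC(C)C)CC(C)C)c3c12 | intermediate
17 | 3-bromo-12H-pyrido[1,2-a:3,4-b']diindole-13-carbaldehyde | O=Cc1c2ccc(Br)cc2n2ccc3c4ccccc4[nH]c3c12 | target

Total step count: 8. Longest linear sequence: 6 steps (steps 3, 4, 5, 6, 7, 8 from 6; equally steps 1, 2, 5, 6, 7, 8 from 1).

Steps most likely to fail

Step 6. The β-keto acetal may lose methanol under the Lewis-acidic titanium and zinc chlorides before the ketyl closes (elimination to a β-methoxy enone), or the ketone may simply be reduced without ring closure. The fallback carries the masked aldehyde as a cyclic acetal, which ionises less readily and re-closes if it does. It sets out from 4: exchange with 2,2-dimethylpropane-1,3-diol (PPTS, toluene, methanol distilled off) should give 2-(5,5-dimethyl-1,3-dioxan-2-yl)-1-(2-nitrophenyl)ethan-1-one F1. Hydrogenation as in step 2 should give 1-(2-aminophenyl)-2-(5,5-dimethyl-1,3-dioxan-2-yl)ethan-1-one F2. Acylation with 10 and pyridine should give 6-bromo-3-cyano-N-{2-[(5,5-dimethyl-1,3-dioxan-2-yl)acetyl]phenyl}-1H-indole-2-carboxamide F3. The TiCl3–zinc coupling should then give 6-bromo-2-{3-[(5,5-dimethyl-1,3-dioxan-2-yl)methyl]-1H-indol-2-yl}-1H-indole-3-carbonitrile F4. Hot aqueous acid (TsOH·H2O, dioxane–water, 100 °C) removes the diol and closes ring C, so the sequence comes back to the route at 15.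

Step 7. Capture of the aldehyde by the nitrile-deactivated N5 may be slow, so that the arylacetaldehyde self-condenses, or the sequence may stall before water is lost. The fallback separates hydrolysis from dehydration and runs the latter under base. It sets out from 12: gentle hydrolysis (AcOH–H2O–THF, 40 °C) should stop at the equilibrium of 13 with the hemiaminal 14, taken on crude. MsCl and Et3N in CH2Cl2 at 0 °C should convert the hydroxyl group into 3-bromo-13-cyano-6,7-dihydro-12H-pyrido[1,2-a:3,4-b']diindol-6-yl methanesulfonate F5. DBU then eliminates methanesulfonic acid across C6–C7, and the sequence comes back at 15.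

Step 8. Hydride addition to the push–pull (vinylogous cyanamide) nitrile may be incomplete, or reduction may run on to the aminomethyl compound. The fallback removes the nitrile and introduces the formyl group by electrophilic substitution. It sets out from 15: hot aqueous H2SO4–AcOH should hydrolyse the nitrile to 3-bromo-12H-pyrido[1,2-a:3,4-b']diindole-13-carboxylic acid F6. Under the same conditions this acid should lose CO2 (protodecarboxylation of an indole-3-carboxylic acid) to give 3-bromo-12H-pyrido[1,2-a:3,4-b']diindole F7. Vilsmeier–Haack formylation (POCl3, DMF, 0 °C to rt) should attack C13, the most nucleophilic carbon of this ring system, to give N-[(3-bromo-12H-pyrido[1,2-a:3,4-b']diindol-13-yl)methylidene]-N-methylmethanaminium chloride F8. Aqueous NaOH hydrolyses this salt, and the sequence comes back at 17.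

Further compounds
F1 | step 6 | 2-(5,5-dimethyl-1,3-dioxan-2-yl)-1-(2-nitrophenyl)ethan-1-one | CC1(C)COC(CC(=O)c2ccccc2[N+](=O)[O-])OC1
F2 | step 6 | 1-(2-aminophenyl)-2-(5,5-dimethyl-1,3-dioxan-2-yl)ethan-1-one | CC1(C)COC(CC(=O)c2ccccc2N)OC1
F3 | step 6 | 6-bromo-3-cyano-N-{2-[(5,5-dimethyl-1,3-dioxan-2-yl)acetyl]phenyl}-1H-indole-2-carboxamide | CC1(C)COC(CC(=O)c2ccccc2NC(=O)c2[nH]c3cc(Br)ccc3c2C#N)OC1
F4 | step 6 | 6-bromo-2-{3-[(5,5-dimethyl-1,3-dioxan-2-yl)methyl]-1H-indol-2-yl}-1H-indole-3-carbonitrile | CC1(C)COC(Cc2c(-c3[nH]c4cc(Br)ccc4c3C#N)[nH]c3ccccc23)OC1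
F5 | step 7 | 3-bromo-13-cyano-6,7-dihydro-12H-pyrido[1,2-a:3,4-b']diindol-6-yl methanesulfonate (racemic) | N#Cc1c2ccc(Br)cc2n2C(OS(C)(=O)=O)Cc3c4ccccc4[nH]c3-c12
F6 | step 8 | 3-bromo-12H-pyrido[1,2-a:3,4-b']diindole-13-carboxylic acid | OC(=O)c1c2ccc(Br)cc2n2ccc3c4ccccc4[nH]c3c12
F7 | step 8 | 3-bromo-12H-pyrido[1,2-a:3,4-b']diindole | c1c2ccc(Br)cc2n2ccc3c4ccccc4[nH]c3c12
F8 | step 8 | N-[(3-bromo-12H-pyrido[1,2-a:3,4-b']diindol-13-yl)methylidene]-N-methylmethanaminium chloride | C[N+](C)=Cc1c2ccc(Br)cc2n2ccc3c4ccccc4[nH]c3c12.[Cl-]
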